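**Retrosynthetic overview**
- Target ⇒ hydroxyl-directed 1,3-anti reduction of the ring ketone of a 4,5-dihydroxy-6-benzoyloxy-2-(benzoyloxymethyl)cyclohex-2-enone, preceded by acetonide removal and double benzoylation.
- CH2O branch ⇒ Morita–Baylis–Hillman hydroxymethylation of a 6-hydroxy-4,5-acetonide cyclohex-2-enone.
- Cyclohexenone (the only ring that is made; the dioxolane comes with the starting material) ⇒ one-pot [4+2] annulation of C2-symmetric D-tartraldehyde acetonide and acetaldehyde: acetyl-anion (Breslow) cross-benzoin at one aldehyde (C1–C6 bond, sets C-6), then intramolecular aldol condensation onto the other aldehyde (C2=C3).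
- Dialdehyde ⇒ (−)-2,3-O-isopropylidene-D-threitol, whose two trans-diol stereocentres relay all the others.

Assumption: compound 1 is bought as the (4R,5R) enantiomer (D-threitol series); locants in the names of 6–9 follow cyclohex-2-en-1-one numbering (C-1 = C=O).

**Step 1**
Reactants: 1 (−)-2,3-O-isopropylidene-D-threitol, [(4R,5R)-2,2-dimethyl-1,3-dioxolane-4,5-diyl]dimethanol
Product: 2 (4S,5S)-2,2-dimethyl-1,3-dioxolane-4,5-dicarbaldehyde (2,3-O-isopropylidene-D-tartraldehyde), used crude
Conditions: (COCl)2, DMSO, CH2Cl2, −78 °C; Et3N, −78 → 0 °C; non-aqueous filtration, concentrate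
Reagents that add atoms: none
Why: Swern (activated-DMSO) oxidation of both primary alcohols at low temperature, where the α-alkoxy stereocentres do not epimerise; the dialdehyde is not purified because it hydrates and oligomerises.

**Step 2**
Reactants: 2 (4S,5S)-2,2-dimethyl-1,3-dioxolane-4,5-dicarbaldehyde; 3 acetaldehyde
Product: 6 (4R,5R,6S)-6-hydroxy-4,5-(isopropylidenedioxy)cyclohex-2-en-1-one, via acyloin keto-aldehyde 4 (not isolated), via cyclic aldol 5 (not isolated)
Conditions: 3 (1.5 equiv, slow addition), 2-(pentafluorophenyl)-6,7-dihydro-5H-pyrrolo[2,1-c][1,2,4]triazol-2-ium tetrafluoroborate (15 mol%), i-Pr2NEt (15 mol%), CH2Cl2, 23 °C; evaporate volatiles; then Bn2NH2+ CF3CO2− (30 mol%), PhMe, 50 °C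
Reagents that add atoms: none
Why: Proposed new method: the triazolylidene turns unhindered acetaldehyde into its Breslow intermediate (an acetyl anion equivalent), which adds under Felkin–Anh control (anti to the α-C–O bond) to one of the two equivalent, α-branched, inductively activated aldehydes of 2 and so sets C-6 cis to the neighbouring acetal oxygen (closest known reaction: NHC-catalysed chemoselective cross-benzoin of aliphatic aldehydes with α-heteroatom-substituted branched aldehydes as pure acceptors); the methyl ketone of 4 then closes onto the remaining aldehyde by ammonium-salt-mediated 6-enolexo aldol addition to 5 and dehydration (closest known reaction: aldol cyclodehydration of 5-oxo-aldehydes to cyclohexenones), which also removes the second aldehyde before a second benzoin can occur.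

**Step 3**
Reactants: 6 (4R,5R,6S)-6-hydroxy-4,5-(isopropylidenedioxy)cyclohex-2-en-1-one
Product: 7 (4R,5R,6S)-6-hydroxy-2-(hydroxymethyl)-4,5-(isopropylidenedioxy)cyclohex-2-en-1-one
Conditions: 37% aq. HCHO, imidazole (1 equiv), THF/H2O 1:1, 23 °C
Reagents that add atoms: formaldehyde, C=O
Why: Morita–Baylis–Hillman reaction, in which imidazole adds reversibly to C-3, the enolate is hydroxymethylated at C-2 and the catalyst is expelled; this is established for 4-oxygenated cyclohexenones and touches no stereocentre.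

**Step 4**
Reactants: 7 (4R,5R,6S)-6-hydroxy-2-(hydroxymethyl)-4,5-(isopropylidenedioxy)cyclohex-2-en-1-one
Product: 8 (4R,5S,6S)-6-(benzoyloxy)-2-[(benzoyloxy)methyl]-4,5-(isopropylidenedioxy)cyclohex-2-en-1-one
Conditions: BzCl (2.4 equiv), pyridine, CH2Cl2, 0 °C
Reagents that add atoms: benzoyl chloride, O=C(Cl)c1ccccc1
Why: Nucleophilic acyl substitution (O-benzoylation) at the only two free hydroxyls, the primary allylic one and the secondary α-ketol one; pyridine without DMAP at 0 °C avoids SN2' attack on the new 2-(acyloxymethyl)enone and enolisation at C-6.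

**Step 5**
Reactants: 8 (4R,5S,6S)-6-(benzoyloxy)-2-[(benzoyloxy)methyl]-4,5-(isopropylidenedioxy)cyclohex-2-en-1-one
Product: 9 (4R,5S,6S)-6-(benzoyloxy)-2-[(benzoyloxy)methyl]-4,5-dihydroxycyclohex-2-en-1-one
Conditions: CF3CO2H/H2O 9:1, CH2Cl2, 0 °C
Reagents that add atoms: none
Why: Acid-catalysed acetal hydrolysis; the strained trans-fused dioxolane cleaves quickly under conditions that leave the benzoates and enone intact and are too acidic for base-type acyl migration or C-6 epimerisation.

**Step 6**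
Reactants: 9 (4R,5S,6S)-6-(benzoyloxy)-2-[(benzoyloxy)methyl]-4,5-dihydroxycyclohex-2-en-1-one
Product: 10 [(3R,4S,5R,6S)-5-(benzoyloxy)-3,4,6-trihydroxycyclohex-1-en-1-yl]methyl benzoate (target, CNP0198957.1)
Conditions: Me4NBH(OAc)3, MeCN/AcOH 1:1, −30 °C; aq. sodium potassium tartrate work-up
Reagents that add atoms: none
Why: Evans–Saksena hydroxyl-directed reduction, in which the 5-OH (β to the ketone) binds boron and delivers hydride to its own face through a six-membered chair transition state, giving the 1,3-anti diol and hence the new carbinol trans to the adjacent benzoate (6S in 10), with the enone C=C and the esters untouched.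

**Compound list**
1 | (−)-2,3-O-isopropylidene-D-threitol, [(4R,5R)-2,2-dimethyl-1,3-dioxolane-4,5-diyl]dimethanol | OC[C@H]1OC(C)(C)O[C@@H]1CO | starting material
2 | (4S,5S)-2,2-dimethyl-1,3-dioxolane-4,5-dicarbaldehyde | O=C[C@H]1OC(C)(C)O[C@@H]1C=O | intermediate
3 | acetaldehyde | CC=O | starting material
4 | (4S,5R)-5-[(1S)-1-hydroxy-2-oxopropyl]-2,2-dimethyl-1,3-dioxolane-4-carbaldehyde (acyloin keto-aldehyde) | O=C[C@H]1OC(C)(C)O[C@@H]1[C@H](O)C(C)=O | intermediate (not isolated)
5 | (2S,3R,4R)-2,5-dihydroxy-3,4-(isopropylidenedioxy)cyclohexan-1-one, C-5 epimers (cyclic aldol) | O=C1CC(O)[C@H]2OC(C)(C)O[C@@H]2[C@@H]1O | intermediate (not isolated)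
6 | (4R,5R,6S)-6-hydroxy-4,5-(isopropylidenedioxy)cyclohex-2-en-1-one (acetonide trans-fused, 6-OH cis to 5-O) | O=C1C=C[C@H]2OC(C)(C)O[C@@H]2[C@@H]1O | intermediate
7 | (4R,5R,6S)-6-hydroxy-2-(hydroxymethyl)-4,5-(isopropylidenedioxy)cyclohex-2-en-1-one | O=C1C(CO)=C[C@H]2OC(C)(C)O[C@@H]2[C@@H]1O | intermediate
8 | (4R,5S,6S)-6-(benzoyloxy)-2-[(benzoyloxy)methyl]-4,5-(isopropylidenedioxy)cyclohex-2-en-1-one | O=C1C(COC(=O)c3ccccc3)=C[C@H]2OC(C)(C)O[C@@H]2[C@@H]1OC(=O)c1ccccc1 | intermediate
9 | (4R,5S,6S)-6-(benzoyloxy)-2-[(benzoyloxy)methyl]-4,5-dihydroxycyclohex-2-en-1-one | O=C1C(COC(=O)c3ccccc3)=C[C@@H](O)[C@H](O)[C@@H]1OC(=O)c1ccccc1 | intermediate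
10 | [(3R,4S,5R,6S)-5-(benzoyloxy)-3,4,6-trihydroxycyclohex-1-en-1-yl]methyl benzoate | O=C(OCC1=C[C@@H](O)[C@H](O)[C@H](OC(=O)c2ccccc2)[C@H]1O)c1ccccc1 | target

**Totals**
Total step count: 6. Longest linear sequence: 6 steps (1 → 10).

**Three steps most likely to fail**

Step 2 (annulation). Risks are acetoin formation, a second benzoin on the other aldehyde, 2 acting as donor, modest diastereoselectivity at C-6, and epimerisation α to the aldehydes or of the α-ketol. The fallback replaces the catalytic acyl anion by a stoichiometric one on a desymmetrised substrate; it sets out from 1 and comes back at 4. Compound 1 is mono-silylated (NaH, TBSCl, THF) to [(4R,5R)-5-({[tert-butyl(dimethyl)silyl]oxy}methyl)-2,2-dimethyl-1,3-dioxolan-4-yl]methanol F1 and Swern-oxidised to the mono-aldehyde F2. 1-Ethoxyvinyllithium (ethyl vinyl ether, t-BuLi, THF, −78 °C) then adds under Felkin–Anh control to give the enol ether carbinol F3. Dilute aqueous oxalic acid hydrolyses the enol ether to the silyl-protected hydroxy methyl ketone F4, and Bu4NF/AcOH removes the silyl group to give the keto diol F5. Selective oxidation of the primary alcohol (TEMPO, PhI(OAc)2, CH2Cl2) gives 4, which is cyclised with Bn2NH2+ CF3CO2− as in the second stage of step 2 to 6.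

Step 3 (hydroxymethylation). The α'-hydroxy, γ-alkoxy enone may aromatise or epimerise at C-6 under the amine/water conditions, and β-addition of the catalyst next to the γ-substituent may be slow. The fallback makes the C–C bond by cross-coupling; it sets out from 6 and comes back at 7. Compound 6 is α-iodinated (I2, pyridine, CH2Cl2, 0 °C) to (4R,5R,6S)-6-hydroxy-2-iodo-4,5-(isopropylidenedioxy)cyclohex-2-en-1-one F6, which is coupled with (tributylstannyl)methanol (Pd(PPh3)4, a zerovalent palladium catalyst, dioxane, 80 °C; Stille hydroxymethylation) to give 7.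

Step 6 (directed reduction). Delivery needs the conformer with an axial 5-OH, so facial selectivity may be incomplete, and the benzoate at C-6 of 9 is cis to the free 5-OH and could migrate. The fallback sets the carbinol by inversion instead; it sets out from 8 and comes back at 10. Luche reduction of 8 (NaBH4, CeCl3·7H2O, MeOH, −78 °C) is expected to occur anti to the axial benzoate and give the cis alcohol [(3R,4S,5R,6R)-5-(benzoyloxy)-6-hydroxy-3,4-(isopropylidenedioxy)cyclohex-1-en-1-yl]methyl benzoate F7. Mitsunobu inversion with chloroacetic acid (PPh3, DIAD, THF, 0 °C) gives the inverted chloroacetate F8. Thiourea (EtOH, 50 °C) removes the chloroacetyl group selectively to give the acetonide of the target F9, and CF3CO2H/H2O as in step 5 then gives 10.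

**Further compounds**
F1 | step 2 | [(4R,5R)-5-({[tert-butyl(dimethyl)silyl]oxy}methyl)-2,2-dimethyl-1,3-dioxolan-4-yl]methanol | CC(C)(C)[Si](C)(C)OC[C@H]1OC(C)(C)O[C@@H]1CO
F2 | step 2 | (4S,5R)-5-({[tert-butyl(dimethyl)silyl]oxy}methyl)-2,2-dimethyl-1,3-dioxolane-4-carbaldehyde | CC(C)(C)[Si](C)(C)OC[C@H]1OC(C)(C)O[C@@H]1C=O
F3 | step 2 | (1S)-1-[(4R,5R)-5-({[tert-butyl(dimethyl)silyl]oxy}methyl)-2,2-dimethyl-1,3-dioxolan-4-yl]-2-ethoxyprop-2-en-1-ol | CC(C)(C)[Si](C)(C)OC[C@H]1OC(C)(C)O[C@@H]1[C@H](O)C(=C)OCC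
F4 | step 2 | (1S)-1-[(4R,5R)-5-({[tert-butyl(dimethyl)silyl]oxy}methyl)-2,2-dimethyl-1,3-dioxolan-4-yl]-1-hydroxypropan-2-one | CC(C)(C)[Si](C)(C)OC[C@H]1OC(C)(C)O[C@@H]1[C@H](O)C(C)=O
F5 | step 2 | (1S)-1-hydroxy-1-[(4R,5R)-5-(hydroxymethyl)-2,2-dimethyl-1,3-dioxolan-4-yl]propan-2-one | OC[C@H]1OC(C)(C)O[C@@H]1[C@H](O)C(C)=O
F6 | step 3 | (4R,5R,6S)-6-hydroxy-2-iodo-4,5-(isopropylidenedioxy)cyclohex-2-en-1-one | O=C1C(I)=C[C@H]2OC(C)(C)O[C@@H]2[C@@H]1O
F7 | step 6 | [(3R,4S,5R,6R)-5-(benzoyloxy)-6-hydroxy-3,4-(isopropylidenedioxy)cyclohex-1-en-1-yl]methyl benzoate | O=C(OCC1=C[C@H]2OC(C)(C)O[C@@H]2[C@H](OC(=O)c2ccccc2)[C@@H]1O)c1ccccc1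
F8 | step 6 | [(3R,4S,5R,6S)-5-(benzoyloxy)-6-(chloroacetoxy)-3,4-(isopropylidenedioxy)cyclohex-1-en-1-yl]methyl benzoate | O=C(OCC1=C[C@H]2OC(C)(C)O[C@@H]2[C@H](OC(=O)c2ccccc2)[C@H]1OC(=O)CCl)c1ccccc1
F9 | step 6 | [(3R,4S,5R,6S)-5-(benzoyloxy)-6-hydroxy-3,4-(isopropylidenedioxy)cyclohex-1-en-1-yl]methyl benzoate | O=C(OCC1=C[C@H]2OC(C)(C)O[C@@H]2[C@H](OC(=O)c2ccccc2)[C@H]1O)c1ccccc1
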